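Halve the coupling partner and watch the rate.

| flask | starting material | coupling partner | free catalyst | time |
|---|---|---|---|---|
| Friday's | 0.500 M | 1.50 M | 0.00100 M |  |
| Wednesday's | 0.300 M | 1.30 M | 0.00100 M |  |
| Monday's | 0.500 M | 1.50 M | 0.00200 M |  |
| Saturday's | 0.500 M | 0.750 M | 0.00100 M |  |
| Sunday's | 0.500 M | 0.230 M | 0.00100 M | 27 h |

| Friday's run: time / h | Friday's run: [target] / M | Wednesday's run: time / h | Wednesday's run: [target] / M | Monday's run: time / h | Monday's run: [target] / M | Saturday's run: time / h | Saturday's run: [target] / M |
|---|---|---|---|---|---|---|---|
| 3.9 | 0.0554 | 3.9 | 0.0336 | 3.9 | 0.1188 | 3.9 | 0.0471 |
| 7.7 | 0.0956 | 7.7 | 0.0613 | 7.7 | 0.2044 | 7.7 | 0.0868 |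
| 12 | 0.1366 | 12 | 0.0832 | 12 | 0.2702 | 12 | 0.1264 |
| 15 | 0.1574 | 15 | 0.1028 | 15 | 0.3027 | 15 | 0.1539 |
| 19 | 0.1869 | 19 | 0.1188 | 19 | 0.3398 | 19 | 0.1836 |
| 23 | 0.2094 | 23 | 0.1319 | 23 | 0.3696 | 23 | 0.2081 |
| 27 | 0.2277 | 27 | 0.1445 | 27 | 0.3919 | 27 | 0.2315 |

(standard deviation of a reading: 0.002 M)

- Overall: starting material + coupling partner -> target, with free catalyst as catalyst.
- Constant volume, constant temperature.
- Bound and free are read together.
- "The second partner" is coupling partner.
- An order is taken over about fifteen percent of the charge, up and down.

* the exponent of [coupling partner] in the starting rate at the charge of the Friday's run (at the point where two percent of the starting material have become target)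
* the exponent of [starting material] in the starting rate at the charge of the Friday's run (at the point where two percent of the starting material have become target) (one fixed amount of target, the same in the runs compared)
* the Wednesday's run starts with 0.200 M less of starting material and of coupling partner than the Friday's run, and with no target. Compared where both hold the same amount of starting material, once fifteen percent of what the Wednesday's run was charged with has turned into target, is the Wednesday's run faster, slower or alike (within a tenth)?
* target in the Sunday's run at 27 h, as a share of the starting material charged

Saturday's run holds half of Friday's coupling partner. At 3.9 h, Friday's run has made 0.0554 M of target and Saturday's run 0.0471 M, a reading of 0.850 for Saturday's run over Friday's. My picture for each catalyst turn is two steps: the catalyst takes up starting material, then meets coupling partner. That gives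

rate = A · c(starting material) · c(coupling partner) / [b · c(starting material) + c(coupling partner)]

Here A holds the catalyst. For a halved charge, the order in coupling partner at Friday's charge comes out as

θ = 1/0.850 − 1 = 0.176

b = θ/(1 − θ) · c(coupling partner)/c(starting material) = 0.642

This b, the step balance, is the first step's speed over the second's at equal concentrations. On the scale b · c(starting material)/c(coupling partner), level steps stand at 1. Friday's charge stands at 0.214 on that scale, so I read θ as the order in coupling partner and 0.824 as the order in starting material. Sunday's charge stands at 1.40, close to level, so coupling partner counts there.

Integrating the rate gives a clock: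

A · t = b · ln[c(coupling partner, start)/c(coupling partner, now)] + ln[c(starting material, start)/c(starting material, now)]

Friday's first reading, put on this clock, gives A = 0.0363 /h.

In Sunday's run, coupling partner is the limiting reagent, capping target at 46.0% of the starting material. Its 27 h supply 0.980 on the clock, and 0.144 M of target costs 0.968, just inside that supply. So I commit to about 28.8%.

Now the test. Compared at equal starting material, Wednesday's and Friday's runs also hold equal coupling partner, so b predicts a ratio of 1. Wednesday's run makes 0.00862 M/h over its first 3.9 h. Friday's run, holding about as much starting material between 19 h and 27 h, makes 0.00510 M/h. These readings put the ratio near 1.69, the nearest they come to the asked point, so I answer that Wednesday's run is faster. One number is not enough, and my Sunday figure, which holds A for the whole 27 h, may read high.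

The forecast gave 0.25, 0.97, faster and 23.5%, below my Sunday figure, by “stepping the saturation law with little catalyst decay”.

The flask gives 0.14, 0.88, faster and 29.9%.

    free catalyst + starting material → catalyst-substrate complex (49.68 /M/h)
    catalyst-substrate complex + coupling partner → target + free catalyst (87.48 /M/h)
    free catalyst + impurity → spent catalyst
    free catalyst + coupling partner → spent catalyst + coupling partner (0.02146 /M/h)

The impurity removes 2.76 × 10⁻⁴ M of Sunday's 0.00100 M of free catalyst at once. Sunday's run without it reaches 36.0% against 29.9%, so the impurity costs 6.2 percentage points. On the clock with b, Sunday's run as it is costs 1.03 and the run without impurity costs 1.43, a factor of 1.39, while giving back the impurity's share raises Sunday's free catalyst by a factor of 1.38.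

The earlier runs and the new flask were generated by integration with constants of no real substance; noise was put on by code.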